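**Retrosynthetic overview**
1. Argophyllin A ⇐ late outer-face epoxidation of the E C1=C10 olefin, after C8 angeloylation and Eschenmoser methylenation of a trans-fused 6,12-lactone.
2. Lactone ⇐ C6 ketone (anti reduction directed by the free C8–OH) carrying a C7–CH2CO2t-Bu arm.
3. Ten-membered ring ⇐ anionic oxy-Cope ring expansion of a trans-1-[(Z)-2-alkoxyvinyl]-2-isopropenylcyclohexanol with enolate alkylation in the same flask (forms C8–C9, breaks C1–C6; sets the E olefin, C8 and C7).
4. Cyclohexanone ⇐ (S)-carvone: Luche reduction, allylic oxidation, Weitz–Scheffer epoxidation and reductive opening set the C3/C4 diol on the six-membered ring.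
5. Ring order: six-membered carbocycle (chiral pool) → ten-membered carbocycle (ring expansion) → γ-lactone → epoxide.

Assumption: ring atoms are numbered as in germacranolides (lactone O on C6, C6–O–C12; angelate on C8; epoxide C1/C10; diol C3/C4). In this numbering the target is (1R,3S,4S,6R,7S,8R,10R), i.e. 1β,10α-epoxy, 3β-OH, 4α-OH/4β-Me, 6α-O, H-7α, 8β-O-angeloyl. TBS = tert-butyldimethylsilyl, TES = triethylsilyl, PMB = 4-methoxybenzyl.

This route is a paper design: none of it has been run, and the stereochemical outcomes were derived by hand from transition-state models.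

**Step 1**
Reactants: 1 (S)-(+)-carvone
Product: 2 (1S,5S)-cis-carveol
Conditions: NaBH4, CeCl3·7H2O, MeOH, −78 to 0 °C
Reagents that add atoms: none
Why: Luche 1,2-reduction, in which hydride attacks the enone carbonyl anti to the isopropenyl group so that the new carbinol centre is cis to it (1S).

**Step 2**
Reactants: 2 (1S,5S)-cis-carveol
Product: 3 cis-carveol TBS ether
Conditions: TBSCl, imidazole, DMF, rt
Reagents that add atoms: tert-butyldimethylsilyl chloride CC(C)(C)[Si](C)(C)Cl
Why: Standard silylation of the allylic alcohol, which also shields the CH–O hydrogen for the next oxidation; no stereocentre changes.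

**Step 3**
Reactants: 3 cis-carveol TBS ether
Product: 4 (4S,6S)-4-(TBS-oxy)-3-methyl-6-(prop-1-en-2-yl)cyclohex-2-en-1-one
Conditions: CrO3, 3,5-dimethylpyrazole, CH2Cl2, −20 °C
Reagents that add atoms: chromium trioxide O=[Cr](=O)=O
Why: Allylic C–H oxidation (Salmond chromium trioxide–dimethylpyrazole oxidation) of the ring CH2 next to the =CH terminus, the usual site for 1-methylcyclohexenes (valencene to nootkatone), while the CH–OTBS hydrogen is shielded and the isopropenyl group is spared; the centre now alpha to the ketone stays cis to C4–O, which is also the thermodynamic arrangement.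

**Step 4**
Reactants: 4 silyloxy enone
Product: 5 (1R,3S,5S,6S)-5-(TBS-oxy)-6-methyl-3-(prop-1-en-2-yl)-7-oxabicyclo[4.1.0]heptan-2-one
Conditions: H2O2 (30% aq), NaOH (cat.), MeOH, 0 °C
Reagents that add atoms: hydrogen peroxide OO
Why: Weitz–Scheffer nucleophilic epoxidation, in which hydroperoxide adds to the enone β-carbon anti to the adjacent silyloxy group (and anti to the isopropenyl group), so the tertiary C–O bond is formed trans to OTBS.

**Step 5**
Reactants: 5 epoxy ketone
Product: 6 (2S,4S,5S)-4-(TBS-oxy)-5-hydroxy-5-methyl-2-(prop-1-en-2-yl)cyclohexan-1-one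
Conditions: SmI2 (2.2 equiv), THF/MeOH, −90 °C
Reagents that add atoms: none
Why: Single-electron reductive opening of the α,β-epoxy ketone (Molander conditions) cleaves only the Cα–O bond, so the tertiary carbinol keeps its configuration and the trans-diol pattern (future 3β,4α) is in place.

**Step 6**
Reactants: 6 β-hydroxy ketone
Product: 7 (2S,4S,5S)-4-(TBS-oxy)-5-methyl-2-(prop-1-en-2-yl)-5-(TES-oxy)cyclohexan-1-one
Conditions: TESOTf, 2,6-lutidine, CH2Cl2, −78 °C
Reagents that add atoms: triethylsilyl trifluoromethanesulfonate CC[Si](CC)(CC)OS(=O)(=O)C(F)(F)F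
Why: Triflate-mediated silylation of the tertiary alcohol, needed so that no β-alkoxide can cause retro-aldol cleavage or misdirect the later hydride delivery; the low temperature leaves the α-stereocentre untouched.

**Step 7**
Reactants: 8 4-methoxybenzyl alcohol; 9 butyl vinyl ether
Product: 10 4-methoxybenzyl vinyl ether
Conditions: Pd(O2CCF3)2 (cat.), 4,7-diphenyl-1,10-phenanthroline (cat.), Et3N (cat.), neat 9, 75 °C
Reagents that add atoms: none
Why: Palladium-catalysed transfer vinylation (transetherification) of the alcohol with the vinyl ether used as solvent.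

**Step 8**
Reactants: 10 4-methoxybenzyl vinyl ether
Product: 12 (Z)-1-bromo-2-[(4-methoxybenzyl)oxy]ethene, via dibromo ether 11 (not isolated)
Conditions: Br2, CH2Cl2, −78 °C; then i-Pr2NEt, −78 °C to rt
Reagents that add atoms: bromine BrBr
Why: Bromine addition to the enol ether followed by amine-induced dehydrobromination through the oxocarbenium ion gives the β-bromo enol ether mainly as the Z isomer (cis effect), which is purified on base-washed silica.

**Step 9**
Reactants: 12 (Z)-bromide; 7 silylated ketone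
Product: 14 (1S,2S,4S,5S)-1-{(Z)-2-[(4-methoxybenzyl)oxy]ethenyl}-4-(TBS-oxy)-5-methyl-2-(prop-1-en-2-yl)-5-(TES-oxy)cyclohexan-1-ol, via vinyllithium 13 (not isolated)
Conditions: t-BuLi (2 equiv), Et2O, −78 °C; then 7, THF, −78 °C
Reagents that add atoms: tert-butyllithium [Li]C(C)(C)C (its lithium is carried only by intermediate 13)
Why: Bromine–lithium exchange with retention of the Z geometry (oxygen-coordinated vinyllithium) and 1,2-addition to the ketone from the equatorial direction, trans to the isopropenyl group, because the axial path is blocked by the syn-axial methyl group, which sets the carbinol centre as 1S with the two alkenyl groups trans-diequatorial.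

**Step 10**
Reactants: 14 divinyl carbinol; 15 tert-butyl bromoacetate
Product: 17 tert-butyl [(1(10)E,3S,4S,7R,8R)-8-(PMB-oxy)-3-(TBS-oxy)-4,10-dimethyl-6-oxo-4-(TES-oxy)cyclodec-1(10)-en-7-yl]acetate, via potassium enolate 16 (not isolated)
Conditions: KN(SiMe3)2, THF, −20 to 10 °C; then 15, −78 °C
Reagents that add atoms: potassium bis(trimethylsilyl)amide C[Si](C)(C)[N-][Si](C)(C)C.[K+] (its potassium is carried only by intermediate 16)
Why: Anionic oxy-Cope rearrangement with enolate alkylation in the same flask, where the trans-diequatorial dialkenyl alkoxide must pass through a trans-decalin-like chair transition state that gives the E C1=C10 olefin and, with the Z alkoxy group axial and potassium-bridged to the alkoxide oxygen, the 8R centre, after which the ring enolate (C8–O held near the enolate plane, which disfavours β-elimination) is alkylated at C7 on its outer face, cis to O8.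

**Step 11**
Reactants: 17 keto ester PMB ether
Product: 18 tert-butyl [(1(10)E,3S,4S,7R,8R)-8-hydroxy-3-(TBS-oxy)-4,10-dimethyl-6-oxo-4-(TES-oxy)cyclodec-1(10)-en-7-yl]acetate
Conditions: DDQ, CH2Cl2/pH 7 phosphate buffer, 0 °C
Reagents that add atoms: none
Why: Oxidative cleavage of the 4-methoxybenzyl ether by DDQ under buffered conditions that leave the silyl ethers, the olefin and the β-hydroxy ketone intact.

**Step 12**
Reactants: 18 β-hydroxy ketone
Product: 19 tert-butyl [(1(10)E,3S,4S,6R,7R,8R)-6,8-dihydroxy-3-(TBS-oxy)-4,10-dimethyl-4-(TES-oxy)cyclodec-1(10)-en-7-yl]acetate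
Conditions: Me4NBH(OAc)3, AcOH/MeCN (1:1), −25 °C
Reagents that add atoms: none
Why: Evans–Saksena reduction, in which the C8 hydroxyl binds boron and delivers hydride intramolecularly to C6 through a chair six-membered transition state, giving the 1,3-anti diol and therefore the 6α (6R) alcohol.

**Step 13**
Reactants: 19 anti-diol ester
Product: 20 8β-hydroxy-3β-(TBS-oxy)-4α-(TES-oxy) trans-6α,12-lactone (3S,4S,6R,7R,8R; 1(10)E)
Conditions: camphor-10-sulfonic acid (cat.), PhMe, 60 °C
Reagents that add atoms: none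
Why: Acid-catalysed lactonisation under equilibrating conditions closes the trans-fused γ-lactone on O6, which lies gauche to the C7 side chain, in preference to a cis lactone on the pseudo-axial 8β-oxygen, as in stable 8β-hydroxy-6α,12-germacranolides such as eupatolide.

**Step 14**
Reactants: 20 hydroxy lactone
Product: 23 8β-hydroxy-3β-(TBS-oxy)-4α-(TES-oxy) α-methylene trans-6α,12-lactone, via Mannich base 21 (not isolated), via ammonium iodide 22 (not isolated)
Conditions: LiN(i-Pr)2 (2.5 equiv), THF, −78 °C (20 added to the base); CH2=NMe2+ I−, −78 to 0 °C; then MeI, MeOH, rt; then NaHCO3 (aq), CH2Cl2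
Reagents that add atoms: Eschenmoser's salt C=[N+](C)C.[I-]; iodomethane CI (its methyl is carried only by intermediate 22)
Why: Eschenmoser α-methylenation, i.e. Mannich reaction of the lactone enolate (the C8 alkoxide forms first and is inert), N-methylation and Hofmann-type elimination, which installs the exocyclic methylene and erases the transient C11 stereocentre.

**Step 15**
Reactants: 23 α-methylene hydroxy lactone; 24 angelic acid
Product: 26 8β-angeloyloxy-3β-(TBS-oxy)-4α-(TES-oxy) α-methylene trans-6α,12-lactone, via mixed anhydride 25 (not isolated)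
Conditions: 2,4,6-trichlorobenzoyl chloride, Et3N, PhMe, rt; then 23, 4-(dimethylamino)pyridine, PhMe, 60 °C
Reagents that add atoms: 2,4,6-trichlorobenzoyl chloride O=C(Cl)c1c(Cl)cc(Cl)cc1Cl (its atoms are carried only by intermediate 25)
Why: Yamaguchi esterification through the mixed anhydride acylates the hindered 8β-hydroxyl with retention at C8 and, in toluene, without isomerising the angelate to the tiglate.

**Step 16**
Reactants: 26 angelate bis-silyl ether
Product: 27 8β-angeloyloxy-3β,4α-dihydroxy α-methylene trans-6α,12-lactone (3S,4S,6R,7R,8R; 1(10)E)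
Conditions: HF·pyridine, pyridine/THF, 0 °C to rt
Reagents that add atoms: none
Why: Fluoride-mediated cleavage of both silyl ethers under buffered conditions that do not touch the lactone, the angelate or the olefin.

**Step 17**
Reactants: 27 diol
Product: 28 argophyllin A
Conditions: mCPBA, NaHCO3, CH2Cl2, 0 °C
Reagents that add atoms: 3-chloroperoxybenzoic acid OOC(=O)c1cccc(Cl)c1
Why: Prilezhaev epoxidation of the only electron-rich olefin, where a trans double bond in a ten-membered ring can be attacked only on its outer face and the conformer with the C10 methyl on the β face (usual for trans-6,12-germacranolides and reinforced by hydrogen bonding of the peracid to the 3β-hydroxyl) gives the 1β,10α-epoxide, i.e. (1R,10R).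

**Compound list**
1 | (S)-(+)-carvone, (5S)-2-methyl-5-(prop-1-en-2-yl)cyclohex-2-en-1-one | CC(=C)[C@@H]1CC(=O)C(C)=CC1 | starting material
2 | (1S,5S)-cis-carveol | CC(=C)[C@@H]1C[C@H](O)C(C)=CC1 | intermediate
3 | tert-butyl(dimethyl){[(1S,5S)-2-methyl-5-(prop-1-en-2-yl)cyclohex-2-en-1-yl]oxy}silane | CC(=C)[C@@H]1C[C@H](O[Si](C)(C)C(C)(C)C)C(C)=CC1 | intermediate
4 | (4S,6S)-4-[(tert-butyldimethylsilyl)oxy]-3-methyl-6-(prop-1-en-2-yl)cyclohex-2-en-1-one | CC(=C)[C@@H]1C[C@H](O[Si](C)(C)C(C)(C)C)C(C)=CC1=O | intermediate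
5 | (1R,3S,5S,6S)-5-[(tert-butyldimethylsilyl)oxy]-6-methyl-3-(prop-1-en-2-yl)-7-oxabicyclo[4.1.0]heptan-2-one | CC(=C)[C@@H]1C[C@H](O[Si](C)(C)C(C)(C)C)[C@@]2(C)O[C@H]2C1=O | intermediate
6 | (2S,4S,5S)-4-[(tert-butyldimethylsilyl)oxy]-5-hydroxy-5-methyl-2-(prop-1-en-2-yl)cyclohexan-1-one | CC(=C)[C@@H]1C[C@H](O[Si](C)(C)C(C)(C)C)[C@@](C)(O)CC1=O | intermediate
7 | (2S,4S,5S)-4-[(tert-butyldimethylsilyl)oxy]-5-methyl-2-(prop-1-en-2-yl)-5-[(triethylsilyl)oxy]cyclohexan-1-one | CC(=C)[C@@H]1C[C@H](O[Si](C)(C)C(C)(C)C)[C@@](C)(O[Si](CC)(CC)CC)CC1=O | intermediate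
8 | 4-methoxybenzyl alcohol | COc1ccc(CO)cc1 | starting material
9 | butyl vinyl ether | CCCCOC=C | starting material
10 | 4-methoxybenzyl vinyl ether | C=COCc1ccc(OC)cc1 | intermediate
11 | 1,2-dibromoethyl 4-methoxybenzyl ether (racemic) | BrCC(Br)OCc1ccc(OC)cc1 | intermediate
12 | (Z)-1-bromo-2-[(4-methoxybenzyl)oxy]ethene | Br/C=C\OCc1ccc(OC)cc1 | intermediate
13 | (Z)-2-[(4-methoxybenzyl)oxy]ethenyllithium | [Li]/C=C\OCc1ccc(OC)cc1 | intermediate
14 | (1S,2S,4S,5S)-4-[(tert-butyldimethylsilyl)oxy]-1-{(Z)-2-[(4-methoxybenzyl)oxy]ethenyl}-5-methyl-2-(prop-1-en-2-yl)-5-[(triethylsilyl)oxy]cyclohexan-1-ol | CC(=C)[C@@H]1C[C@H](O[Si](C)(C)C(C)(C)C)[C@@](C)(O[Si](CC)(CC)CC)C[C@@]1(O)/C=C\OCc2ccc(OC)cc2 | intermediate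
15 | tert-butyl bromoacetate | BrCC(=O)OC(C)(C)C | starting material
16 | potassium (1(10)E,6Z,3S,4S,8R)-7-unsubstituted ring enolate: 8-(PMB-oxy)-3-(TBS-oxy)-4,10-dimethyl-4-(TES-oxy)cyclodeca-1(10),6-dien-6-olate (C5 and C8 trans across C6=C7) | C1/C(C)=C/C[C@H](O[Si](C)(C)C(C)(C)C)[C@@](C)(O[Si](CC)(CC)CC)C/C([O-])=C/[C@@H]1OCc2ccc(OC)cc2.[K+] | intermediate
17 | tert-butyl [(1(10)E,3S,4S,7R,8R)-8-(PMB-oxy)-3-(TBS-oxy)-4,10-dimethyl-6-oxo-4-(TES-oxy)cyclodec-1(10)-en-7-yl]acetate | C1/C(C)=C/C[C@H](O[Si](C)(C)C(C)(C)C)[C@@](C)(O[Si](CC)(CC)CC)CC(=O)[C@H](CC(=O)OC(C)(C)C)[C@@H]1OCc2ccc(OC)cc2 | intermediate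
18 | tert-butyl [(1(10)E,3S,4S,7R,8R)-8-hydroxy-3-(TBS-oxy)-4,10-dimethyl-6-oxo-4-(TES-oxy)cyclodec-1(10)-en-7-yl]acetate | C1/C(C)=C/C[C@H](O[Si](C)(C)C(C)(C)C)[C@@](C)(O[Si](CC)(CC)CC)CC(=O)[C@H](CC(=O)OC(C)(C)C)[C@@H]1O | intermediate
19 | tert-butyl [(1(10)E,3S,4S,6R,7R,8R)-6,8-dihydroxy-3-(TBS-oxy)-4,10-dimethyl-4-(TES-oxy)cyclodec-1(10)-en-7-yl]acetate (6α,8β-diol) | C1/C(C)=C/C[C@H](O[Si](C)(C)C(C)(C)C)[C@@](C)(O[Si](CC)(CC)CC)C[C@@H](O)[C@H](CC(=O)OC(C)(C)C)[C@@H]1O | intermediate
20 | 8β-hydroxy-3β-(TBS-oxy)-4α-(TES-oxy)-4β,10-dimethyl trans-6α,12-lactone, (3S,4S,6R,7R,8R), 1(10)E | C1/C(C)=C/C[C@H](O[Si](C)(C)C(C)(C)C)[C@@](C)(O[Si](CC)(CC)CC)C[C@H]2OC(=O)C[C@@H]2[C@@H]1O | intermediate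
21 | 11-(dimethylaminomethyl) derivative of 20 (C11 epimer mixture) | C1/C(C)=C/C[C@H](O[Si](C)(C)C(C)(C)C)[C@@](C)(O[Si](CC)(CC)CC)C[C@H]2OC(=O)C(CN(C)C)[C@@H]2[C@@H]1O | intermediate
22 | 11-(trimethylammoniomethyl) derivative of 20, iodide | C1/C(C)=C/C[C@H](O[Si](C)(C)C(C)(C)C)[C@@](C)(O[Si](CC)(CC)CC)C[C@H]2OC(=O)C(C[N+](C)(C)C)[C@@H]2[C@@H]1O.[I-] | intermediate
23 | 8β-hydroxy-3β-(TBS-oxy)-4α-(TES-oxy) 11(13)-methylene trans-6α,12-lactone, (3S,4S,6R,7R,8R), 1(10)E | C1/C(C)=C/C[C@H](O[Si](C)(C)C(C)(C)C)[C@@](C)(O[Si](CC)(CC)CC)C[C@H]2OC(=O)C(=C)[C@@H]2[C@@H]1O | intermediate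
24 | angelic acid, (Z)-2-methylbut-2-enoic acid | C/C=C(/C)C(=O)O | starting material
25 | (Z)-2-methylbut-2-enoic 2,4,6-trichlorobenzoic anhydride | C/C=C(/C)C(=O)OC(=O)c1c(Cl)cc(Cl)cc1Cl | intermediate
26 | 8β-angeloyloxy-3β-(TBS-oxy)-4α-(TES-oxy) 11(13)-methylene trans-6α,12-lactone, (3S,4S,6R,7R,8R), 1(10)E | C1/C(C)=C/C[C@H](O[Si](C)(C)C(C)(C)C)[C@@](C)(O[Si](CC)(CC)CC)C[C@H]2OC(=O)C(=C)[C@@H]2[C@@H]1OC(=O)/C(C)=C\C | intermediate
27 | 8β-angeloyloxy-3β,4α-dihydroxy 11(13)-methylene trans-6α,12-lactone, (3S,4S,6R,7R,8R), 1(10)E (1,10-deoxy-argophyllin A) | C1/C(C)=C/C[C@H](O)[C@@](C)(O)C[C@H]2OC(=O)C(=C)[C@@H]2[C@@H]1OC(=O)/C(C)=C\C | intermediate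
28 | argophyllin A, (1R,3S,4S,6R,7S,8R,10R) | C=C1C(=O)O[C@@H]2C[C@](C)(O)[C@@H](O)C[C@H]3O[C@]3(C)C[C@@H](OC(=O)/C(C)=C\C)[C@@H]12 | target

**Totals**
Total step count: 17. Longest linear sequence: 15 steps (steps 1–6 and 9–17, from (S)-carvone); steps 7–8 build the vinyl bromide side branch.

**Three steps most likely to fail, with fallbacks**

Step 3, the allylic oxidation, may attack the CH–OTBS hydrogen or give poor conversion next to the isopropenyl-bearing carbon. The fallback avoids C–H oxidation altogether; it sets out from compound 3 and comes back at compound 4. mCPBA epoxidises the ring olefin of 3 to the 1,6-epoxide F1 (either face serves). PhSeNa (from PhSeSePh and NaBH4 in EtOH) opens it at the secondary carbon to the trans hydroxy selenide F2. H2O2 oxidises this to the selenoxide F3, which undergoes syn-elimination away from the carbinol carbon to the tertiary allylic alcohol F4. Pyridinium chlorochromate C5H5NH[CrO3Cl] then effects the Babler–Dauben oxidative transposition of F4 to enone 4.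

Step 10, the tandem oxy-Cope/alkylation, carries three risks: the Z alkoxy group sits axial in the chair, the β-alkoxy enolate may eliminate, and the alkylation may be unselective at C7 or suffer proton transfer. The fallback separates the two events and forms the C7–C11 bond by a neutral radical process instead of an ionic one; it sets out from compound 14 and comes back at compound 17. The oxy-Cope enolate is quenched cold with Me3SiCl to give the trimethylsilyl enol ether F5. Et3B/air-initiated addition of tert-butyl iodoacetate to F5 (electrophilic radical adds to C7 on the outer face, iodine transfer, loss of Me3SiI) then returns keto ester 17.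

Step 17, the final epoxidation, depends on the conformer population of the ten-membered ring and could give the wrong face or a mixture. The fallback replaces substrate control by reagent control and inverts the order of the last two operations; it sets out from compound 26 and comes back at compound 28. Shi epoxidation of 26 gives the epoxy bis-silyl ether F6. Conditions: 1,2:4,5-di-O-isopropylidene-β-D-erythro-2,3-hexodiulo-2,6-pyranose as ketone catalyst, KHSO5 (as 2KHSO5·KHSO4·K2SO4), K2CO3 buffer, MeCN/dimethoxymethane/H2O, 0 °C. This method is at its best with trans-trisubstituted olefins and gives the (R,R) sense needed here. Buffered fluoride (Bu4NF/AcOH, THF) then removes both silyl groups to give 28.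

**Further compounds**
F1 | step 3 | tert-butyl(dimethyl){[1-methyl-4-(prop-1-en-2-yl)-7-oxabicyclo[4.1.0]heptan-2-yl]oxy}silane (epoxide anti to OTBS shown) | CC(=C)[C@@H]1C[C@H](O[Si](C)(C)C(C)(C)C)[C@@]2(C)O[C@H]2C1
F2 | step 3 | 2-[(tert-butyldimethylsilyl)oxy]-1-methyl-6-(phenylselanyl)-4-(prop-1-en-2-yl)cyclohexan-1-ol (trans hydroxy selenide) | CC(=C)[C@@H]1C[C@H](O[Si](C)(C)C(C)(C)C)[C@@](C)(O)[C@H]([Se]c2ccccc2)C1
F3 | step 3 | selenoxide of F2 | CC(=C)[C@@H]1C[C@H](O[Si](C)(C)C(C)(C)C)[C@@](C)(O)[C@H]([Se](=O)c2ccccc2)C1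
F4 | step 3 | 6-[(tert-butyldimethylsilyl)oxy]-1-methyl-4-(prop-1-en-2-yl)cyclohex-2-en-1-ol | CC(=C)[C@@H]1C[C@H](O[Si](C)(C)C(C)(C)C)[C@@](C)(O)C=C1
F5 | step 10 | trimethylsilyl enol ether corresponding to enolate 16 | C1/C(C)=C/C[C@H](O[Si](C)(C)C(C)(C)C)[C@@](C)(O[Si](CC)(CC)CC)C/C(O[Si](C)(C)C)=C/[C@@H]1OCc2ccc(OC)cc2
F6 | step 17 | 3-O-TBS-4-O-TES argophyllin A (1β,10α-epoxide of 26) | C1[C@@]3(C)O[C@@H]3C[C@H](O[Si](C)(C)C(C)(C)C)[C@@](C)(O[Si](CC)(CC)CC)C[C@H]2OC(=O)C(=C)[C@@H]2[C@@H]1OC(=O)/C(C)=C\C
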